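**Retrosynthetic overview**
- The oxirane is closed last from a C14/C15 diol, and the two acids are carried as 2-(trimethylsilyl)ethyl esters that are cleaved by fluoride in the final step.
- The tetrahydropyran comes from cationic cyclodehydration of a bis-tertiary C8/C13 diol (C8–O bond), the diol from a C8 cyclohexanone and MeLi.
- The C9 side chain comes from aldol condensation/hydrogenation with a C11–C15 aldehyde built from D-mannitol; the C10 quaternary centre comes from a Mukaiyama–Michael addition to a 4-substituted 3-methylcyclohex-2-enone.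
- That cyclohexenone (the carbocycle of the target) is closed by an intramolecular aldol condensation of a 3-substituted heptane-2,6-dione obtained from (R)-carvone by gem-dimethylation, conjugate reduction and double ozonolysis.
- Ring order: carbocycle (aldol), then tetrahydropyran (cyclodehydration), then oxirane (Williamson closure).

Assumption: labdane-type locants (C1–C20) are used in the explanations only; in them the target is (5S,8S,9S,10R,13R,14R), with C5 = ring CH bearing CMe2CO2H, C10 = ring carbon bearing CH3/CH2CO2H, C9 = ring CH bearing the chain, C8/C13 = the two O-bearing carbons, C14/C15 = oxirane.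

**Route**

Step 1
Reactants: 1 (R)-(−)-carvone
Product: 3 (5R)-2,6-dimethyl-5-(prop-1-en-2-yl)cyclohex-2-en-1-one (C6 epimer mixture), via lithium dienolate 2 (not isolated)
Conditions: LiN(iPr)2, THF, −78 °C; then MeI, −78 → 0 °C
Reagents that add atoms: iodomethane, CI
Why: Kinetic alpha'-deprotonation and SN2 enolate methylation; the new C6 centre is an epimer mixture that becomes quaternary in step 2.

Step 2
Reactants: 3 (5R)-2,6-dimethyl-5-(prop-1-en-2-yl)cyclohex-2-en-1-one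
Product: 5 (5S)-2,6,6-trimethyl-5-(prop-1-en-2-yl)cyclohex-2-en-1-one, via lithium dienolate 4 (not isolated)
Conditions: LiN(iPr)2, THF, −78 °C; then MeI, DMPU, −78 → 0 °C
Reagents that add atoms: iodomethane, CI
Why: A second kinetic enolate alkylation at the same alpha' carbon gives the gem-dimethyl group (future C4 with C18/C19); the carvone stereocentre is untouched (descriptor changes by priority only).

Step 3
Reactants: 5 (5S)-2,6,6-trimethyl-5-(prop-1-en-2-yl)cyclohex-2-en-1-one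
Product: 7 trimethyl{[(5S)-2,6,6-trimethyl-5-(prop-1-en-2-yl)cyclohex-1-en-1-yl]oxy}silane, via lithium enolate 6 (not isolated)
Conditions: LiBH(sec-Bu)3, THF, −78 °C; then Me3SiCl, Et3N, −78 → 0 °C
Reagents that add atoms: chlorotrimethylsilane, C[Si](C)(C)Cl
Why: Conjugate (1,4) hydride reduction of the hindered enone gives the only possible enolate (the other alpha carbon is quaternary), which is O-silylated to the regiodefined silyl enol ether.

Step 4
Reactants: 7 trimethyl{[(5S)-2,6,6-trimethyl-5-(prop-1-en-2-yl)cyclohex-1-en-1-yl]oxy}silane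
Product: 9 (3R)-3-acetyl-2,2-dimethyl-6-oxoheptanoic acid, via peroxyketal silyl ester 8 (not isolated)
Conditions: O3, CH2Cl2/MeOH (4:1), −78 °C; then Me2S, −78 °C → rt, aqueous work-up
Reagents that add atoms: ozone, [O-][O+]=O
Why: Ozonolysis cleaves the enol ether C=C (ring opening to C3 acid and C8 methyl ketone) and the isopropenyl group (to the C10 acetyl), leaving the carvone stereocentre as C5.

Step 5
Reactants: 9 (3R)-3-acetyl-2,2-dimethyl-6-oxoheptanoic acid; 10 2-(trimethylsilyl)ethanol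
Product: 11 2-(trimethylsilyl)ethyl (3R)-3-acetyl-2,2-dimethyl-6-oxoheptanoate
Conditions: PPh3, DIAD, THF, 0 °C → rt
Reagents that add atoms: none
Why: Mitsunobu esterification, in which the hindered carboxylate acts as nucleophile on the activated primary alcohol, so steric hindrance at the acid does not matter.

Step 6 (key ring closure)
Reactants: 11 2-(trimethylsilyl)ethyl (3R)-3-acetyl-2,2-dimethyl-6-oxoheptanoate
Product: 14 2-(trimethylsilyl)ethyl 2-methyl-2-[(1S)-2-methyl-4-oxocyclohex-2-en-1-yl]propanoate, via pyrrolidine enamine 12 (not isolated), via cyclic aldol 13 (not isolated)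
Conditions: pyrrolidine (1.2 equiv), AcOH (0.3 equiv), toluene, 80 °C, Dean–Stark; then aq. NaOAc/AcOH, 50 °C
Reagents that add atoms: none
Why: Enamine-mediated intramolecular aldol condensation (6-enolendo, Hajos–Parrish type): only the unhindered methyl ketone forms an enamine, whose terminal carbon (C9) attacks the acetyl carbonyl (C10), and dehydration gives the conjugated enone with C5 unchanged.

Step 7
Reactants: 15 1,2:5,6-di-O-isopropylidene-D-mannitol
Product: 16 (R)-2,2-dimethyl-1,3-dioxolane-4-carbaldehyde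
Conditions: NaIO4, NaHCO3, CH2Cl2/H2O, 0 °C → rt
Reagents that add atoms: none
Why: Periodate glycol cleavage (Malaprade) of the central diol gives two equivalents of the aldehyde, whose stereocentre (future C14) comes from D-mannitol.

Step 8
Reactants: 16 (R)-2,2-dimethyl-1,3-dioxolane-4-carbaldehyde
Product: 17 1-[(4R)-2,2-dimethyl-1,3-dioxolan-4-yl]but-3-en-1-ol (carbinol epimers)
Conditions: CH2=CHCH2MgBr, Et2O, −78 °C
Reagents that add atoms: allylmagnesium bromide, C=CC[Mg]Br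
Why: Grignard 1,2-addition; the carbinol configuration is irrelevant because it is oxidised in step 9.

Step 9
Reactants: 17 1-[(4R)-2,2-dimethyl-1,3-dioxolan-4-yl]but-3-en-1-ol
Product: 18 1-[(4R)-2,2-dimethyl-1,3-dioxolan-4-yl]but-3-en-1-one
Conditions: Dess–Martin periodinane, NaHCO3, CH2Cl2, 0 °C
Reagents that add atoms: none
Why: Buffered Dess–Martin oxidation gives the beta,gamma-unsaturated ketone without base, so neither alkene migration nor epimerisation of the alpha-alkoxy centre is expected.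

Step 10
Reactants: 18 1-[(4R)-2,2-dimethyl-1,3-dioxolan-4-yl]but-3-en-1-one
Product: 19 (2R)-2-[(4R)-2,2-dimethyl-1,3-dioxolan-4-yl]pent-4-en-2-ol
Conditions: CeCl3 (dried), MeLi, THF, −78 °C
Reagents that add atoms: methyllithium, [Li]C
Why: Non-basic organocerium 1,2-addition under Felkin–Anh control (methyl enters anti to the dioxolane C–O bond) sets the tertiary carbinol C13 as (2R) while suppressing enolisation of the acidic allyl ketone.

Step 11
Reactants: 19 (2R)-2-[(4R)-2,2-dimethyl-1,3-dioxolan-4-yl]pent-4-en-2-ol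
Product: 20 {[(2R)-2-[(4R)-2,2-dimethyl-1,3-dioxolan-4-yl]pent-4-en-2-yl]oxy}triethylsilane
Conditions: Et3SiOTf, 2,6-lutidine, CH2Cl2, −78 → 0 °C
Reagents that add atoms: triethylsilyl trifluoromethanesulfonate, CC[Si](CC)(CC)OS(=O)(=O)C(F)(F)F
Why: Silyl triflate silylation of the hindered tertiary alcohol prevents retro-aldol and Lewis-acid complexation in the later aldol step.

Step 12
Reactants: 20 {[(2R)-2-[(4R)-2,2-dimethyl-1,3-dioxolan-4-yl]pent-4-en-2-yl]oxy}triethylsilane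
Product: 22 (3R)-3-[(4R)-2,2-dimethyl-1,3-dioxolan-4-yl]-3-[(triethylsilyl)oxy]butanal, via ozonide 21 (not isolated)
Conditions: O3, CH2Cl2, −78 °C; then PPh3, −78 °C → rt
Reagents that add atoms: ozone, [O-][O+]=O
Why: Ozonolysis with reductive work-up turns the allyl group into the CH2–CHO unit (C12–C11) without touching the two stereocentres.

Step 13
Reactants: 10 2-(trimethylsilyl)ethanol
Product: 23 2-(trimethylsilyl)ethyl acetate
Conditions: AcCl, pyridine, CH2Cl2, 0 °C
Reagents that add atoms: acetyl chloride, CC(=O)Cl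
Why: Simple O-acylation gives the acetate that carries the C1–C2 unit and its fluoride-labile ester group.

Step 14
Reactants: 23 2-(trimethylsilyl)ethyl acetate
Product: 25 tert-butyldimethyl({1-[2-(trimethylsilyl)ethoxy]ethenyl}oxy)silane, via lithium enolate 24 (not isolated)
Conditions: LiN(iPr)2, THF, −78 °C; then t-BuMe2SiCl, DMPU, −78 °C → rt
Reagents that add atoms: tert-butylchlorodimethylsilane, CC(C)(C)[Si](C)(C)Cl
Why: O-silylation of the ester enolate gives the ketene silyl acetal needed as a soft acetate nucleophile.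

Step 15
Reactants: 14 2-(trimethylsilyl)ethyl 2-methyl-2-[(1S)-2-methyl-4-oxocyclohex-2-en-1-yl]propanoate; 25 tert-butyldimethyl({1-[2-(trimethylsilyl)ethoxy]ethenyl}oxy)silane; 22 (3R)-3-[(4R)-2,2-dimethyl-1,3-dioxolan-4-yl]-3-[(triethylsilyl)oxy]butanal
Product: 27 2-(trimethylsilyl)ethyl 2-[(1S,2R)-3-{(3R)-3-[(4R)-2,2-dimethyl-1,3-dioxolan-4-yl]-1-hydroxy-3-[(triethylsilyl)oxy]butyl}-2-methyl-4-oxo-2-{2-oxo-2-[2-(trimethylsilyl)ethoxy]ethyl}cyclohexyl]-2-methylpropanoate (epimers at C9 and C11), via silyl enol ether 26 (not isolated)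
Conditions: t-BuMe2SiOTf (0.1 equiv), CH2Cl2, −78 → −40 °C; then 22, BF3·OEt2, −78 °C
Reagents that add atoms: none
Why: Mukaiyama–Michael addition of the ketene silyl acetal to the enone face opposite the bulky C5 substituent sets the C10 quaternary centre (CH2CO2R trans to C5–C4), and the regiodefined silyl enol ether then undergoes a BF3-mediated Mukaiyama aldol addition at C9.

Step 16
Reactants: 27 aldol adduct of step 15
Product: 29 2-(trimethylsilyl)ethyl 2-[(1S,2R)-3-{(3R)-3-[(4R)-2,2-dimethyl-1,3-dioxolan-4-yl]-3-[(triethylsilyl)oxy]butylidene}-2-methyl-4-oxo-2-{2-oxo-2-[2-(trimethylsilyl)ethoxy]ethyl}cyclohexyl]-2-methylpropanoate (E/Z mixture), via mesylate 28 (not isolated)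
Conditions: MsCl, Et3N, CH2Cl2, 0 °C; then DBU, rt
Reagents that add atoms: none
Why: Mesylation and E1cB elimination give the exocyclic enone, erasing the C9/C11 epimer mixture so that the C9 hydrogen can be introduced last.

Step 17
Reactants: 29 exocyclic enone of step 16
Product: 30 2-(trimethylsilyl)ethyl 2-[(1S,2R,3S)-3-{(3R)-3-[(4R)-2,2-dimethyl-1,3-dioxolan-4-yl]-3-[(triethylsilyl)oxy]butyl}-2-methyl-4-oxo-2-{2-oxo-2-[2-(trimethylsilyl)ethoxy]ethyl}cyclohexyl]-2-methylpropanoate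
Conditions: H2 (1 atm), Pd/C (10% palladium on carbon), EtOAc, rt
Reagents that add atoms: none
Why: Heterogeneous catalytic hydrogenation delivers hydrogen to C9 from the face opposite the C10 methyl and the C5 substituent, so the side chain ends up cis to the C10 methyl (equatorial), and C9 stays epimerisable toward this same isomer.

Step 18
Reactants: 30 ketone of step 17
Product: 31 2-(trimethylsilyl)ethyl 2-[(1S,2R,3S)-3-{(3R)-3-[(4R)-2,2-dimethyl-1,3-dioxolan-4-yl]-3-[(triethylsilyl)oxy]butyl}-4-hydroxy-2,4-dimethyl-2-{2-oxo-2-[2-(trimethylsilyl)ethoxy]ethyl}cyclohexyl]-2-methylpropanoate (C8 epimers)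
Conditions: CeCl3 (dried), MeLi, THF, −78 °C
Reagents that add atoms: methyllithium, [Li]C
Why: Organocerium 1,2-addition to the hindered ketone installs C17 without attacking the esters; the C8 carbinol configuration does not matter because C8 is ionised in step 19.

Step 19
Reactants: 31 tertiary alcohol of step 18
Product: 34 2-(trimethylsilyl)ethyl 2-[(2R,4aS,5R,6S,8aS)-2-[(1R)-1,2-dihydroxyethyl]-2,5,8a-trimethyl-5-{2-oxo-2-[2-(trimethylsilyl)ethoxy]ethyl}octahydro-2H-chromen-6-yl]-2-methylpropanoate, via diol 32 (not isolated), via pyran acetonide 33 (not isolated)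
Conditions: TsOH·H2O (0.2 equiv), MeNO2, 0 °C → rt; then AcOH/H2O (4:1), 45 °C
Reagents that add atoms: none
Why: Acid removes the silyl ether and ionises the tertiary C8 alcohol, and the cation is captured by the C13 hydroxyl from the equatorial side (SN1 cyclodehydration, as in sclareol-type oxide formation) to give the trans-fused tetrahydropyran with the C8 methyl axial; aqueous acid then hydrolyses the acetonide.

Step 20
Reactants: 34 pyran diol of step 19
Product: 36 2-(trimethylsilyl)ethyl 2-[(2R,4aS,5R,6S,8aS)-2,5,8a-trimethyl-2-[(2R)-oxiran-2-yl]-5-{2-oxo-2-[2-(trimethylsilyl)ethoxy]ethyl}octahydro-2H-chromen-6-yl]-2-methylpropanoate, via monotosylate 35 (not isolated)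
Conditions: TsCl, Et3N, Bu2SnO (2 mol %), CH2Cl2, 0 °C; then DBU, rt
Reagents that add atoms: none
Why: Stannylene-catalysed selective sulfonylation of the primary hydroxyl followed by intramolecular Williamson displacement closes the oxirane with retention at C14, since its C–O bond is never broken.

Step 21
Reactants: 36 bis[2-(trimethylsilyl)ethyl] ester of step 20
Product: 37 2-[(2R,4aS,5R,6S,8aS)-5-(carboxymethyl)-2,5,8a-trimethyl-2-[(2R)-oxiran-2-yl]octahydro-2H-chromen-6-yl]-2-methylpropanoic acid (CNP0160287.1)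
Conditions: Bu4NF, THF, 0 °C → rt; NaH2PO4 buffer (pH 5) work-up
Reagents that add atoms: none
Why: Fluoride-induced beta-elimination of both 2-(trimethylsilyl)ethyl esters releases the acids under conditions that are independent of carbonyl hindrance and leave the epoxide and all stereocentres untouched.

**Compound list**

1 | (R)-(−)-carvone, (5R)-2-methyl-5-(prop-1-en-2-yl)cyclohex-2-en-1-one | CC1=CC[C@H](CC1=O)C(C)=C | starting material
2 | lithium dienolate of 1 (OLi on C1, C1=C6) | CC1=CC[C@H](C=C1O[Li])C(C)=C | intermediate (not isolated)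
3 | (5R)-2,6-dimethyl-5-(prop-1-en-2-yl)cyclohex-2-en-1-one, C6 epimer mixture | CC1=CC[C@H](C(C)C1=O)C(C)=C | intermediate
4 | lithium dienolate of 3 | CC1=CC[C@H](C(C)=C1O[Li])C(C)=C | intermediate (not isolated)
5 | (5S)-2,6,6-trimethyl-5-(prop-1-en-2-yl)cyclohex-2-en-1-one | CC1=CC[C@H](C(C)(C)C1=O)C(C)=C | intermediate
6 | lithium (5S)-2,6,6-trimethyl-5-(prop-1-en-2-yl)cyclohex-1-en-1-olate | CC1=C(O[Li])C(C)(C)[C@@H](CC1)C(C)=C | intermediate (not isolated)
7 | trimethyl{[(5S)-2,6,6-trimethyl-5-(prop-1-en-2-yl)cyclohex-1-en-1-yl]oxy}silane | CC1=C(O[Si](C)(C)C)C(C)(C)[C@@H](CC1)C(C)=C | intermediate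
8 | trimethylsilyl (3R)-6-hydroperoxy-3-(1-hydroperoxy-1-methoxyethyl)-6-methoxy-2,2-dimethylheptanoate (peroxyketal epimers) | CC(C)(C(=O)O[Si](C)(C)C)[C@H](C(C)(OC)OO)CCC(C)(OC)OO | intermediate (not isolated)
9 | (3R)-3-acetyl-2,2-dimethyl-6-oxoheptanoic acid | CC(C)(C(=O)O)[C@H](C(C)=O)CCC(C)=O | intermediate
10 | 2-(trimethylsilyl)ethanol | C[Si](C)(C)CCO | starting material
11 | 2-(trimethylsilyl)ethyl (3R)-3-acetyl-2,2-dimethyl-6-oxoheptanoate | CC(C)(C(=O)OCC[Si](C)(C)C)[C@H](C(C)=O)CCC(C)=O | intermediate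
12 | 2-(trimethylsilyl)ethyl (3R)-3-acetyl-2,2-dimethyl-6-(pyrrolidin-1-yl)hept-6-enoate | CC(C)(C(=O)OCC[Si](C)(C)C)[C@H](C(C)=O)CCC(=C)N1CCCC1 | intermediate (not isolated)
13 | 2-(trimethylsilyl)ethyl 2-[(1R)-2-hydroxy-2-methyl-4-oxocyclohexyl]-2-methylpropanoate (C2 epimers) | CC(C)(C(=O)OCC[Si](C)(C)C)[C@H]1CCC(=O)CC1(C)O | intermediate (not isolated)
14 | 2-(trimethylsilyl)ethyl 2-methyl-2-[(1S)-2-methyl-4-oxocyclohex-2-en-1-yl]propanoate | CC(C)(C(=O)OCC[Si](C)(C)C)[C@H]1CCC(=O)C=C1C | intermediate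
15 | 1,2:5,6-di-O-isopropylidene-D-mannitol | O[C@H]([C@H]1COC(C)(C)O1)[C@H](O)[C@H]1COC(C)(C)O1 | starting material
16 | (R)-2,2-dimethyl-1,3-dioxolane-4-carbaldehyde | O=C[C@H]1COC(C)(C)O1 | intermediate
17 | 1-[(4R)-2,2-dimethyl-1,3-dioxolan-4-yl]but-3-en-1-ol (carbinol epimers) | C=CCC(O)[C@H]1COC(C)(C)O1 | intermediate
18 | 1-[(4R)-2,2-dimethyl-1,3-dioxolan-4-yl]but-3-en-1-one | C=CCC(=O)[C@H]1COC(C)(C)O1 | intermediate
19 | (2R)-2-[(4R)-2,2-dimethyl-1,3-dioxolan-4-yl]pent-4-en-2-ol | C=CC[C@@](C)(O)[C@H]1COC(C)(C)O1 | intermediate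
20 | {[(2R)-2-[(4R)-2,2-dimethyl-1,3-dioxolan-4-yl]pent-4-en-2-yl]oxy}triethylsilane | C=CC[C@@](C)(O[Si](CC)(CC)CC)[C@H]1COC(C)(C)O1 | intermediate
21 | ozonide of 20 (3-substituted 1,2,4-trioxolane) | C1(OCOO1)C[C@@](C)(O[Si](CC)(CC)CC)[C@H]2COC(C)(C)O2 | intermediate (not isolated)
22 | (3R)-3-[(4R)-2,2-dimethyl-1,3-dioxolan-4-yl]-3-[(triethylsilyl)oxy]butanal | O=CC[C@@](C)(O[Si](CC)(CC)CC)[C@H]1COC(C)(C)O1 | intermediate
23 | 2-(trimethylsilyl)ethyl acetate | CC(=O)OCC[Si](C)(C)C | intermediate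
24 | lithium enolate of 23 | C=C(O[Li])OCC[Si](C)(C)C | intermediate (not isolated)
25 | tert-butyldimethyl({1-[2-(trimethylsilyl)ethoxy]ethenyl}oxy)silane | C=C(OCC[Si](C)(C)C)O[Si](C)(C)C(C)(C)C | intermediate
26 | 2-(trimethylsilyl)ethyl 2-[(1S,2R)-4-[(tert-butyldimethylsilyl)oxy]-2-methyl-2-{2-oxo-2-[2-(trimethylsilyl)ethoxy]ethyl}cyclohex-3-en-1-yl]-2-methylpropanoate | CC(C)(C(=O)OCC[Si](C)(C)C)[C@H]1CCC(O[Si](C)(C)C(C)(C)C)=C[C@]1(C)CC(=O)OCC[Si](C)(C)C | intermediate (not isolated)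
27 | aldol adduct: as 30 but with a 1-hydroxy group on the butyl chain (C11), epimers at C9 and C11 | CC(C)(C(=O)OCC[Si](C)(C)C)[C@H]1CCC(=O)C(C(O)C[C@@](C)(O[Si](CC)(CC)CC)[C@H]2COC(C)(C)O2)[C@]1(C)CC(=O)OCC[Si](C)(C)C | intermediate
28 | C11 methanesulfonate of 27 | CC(C)(C(=O)OCC[Si](C)(C)C)[C@H]1CCC(=O)C(C(OS(C)(=O)=O)C[C@@](C)(O[Si](CC)(CC)CC)[C@H]2COC(C)(C)O2)[C@]1(C)CC(=O)OCC[Si](C)(C)C | intermediate (not isolated)
29 | exocyclic enone: (1S,2R)-3-butylidene analogue of 30 (C9=C11, E/Z mixture) | CC(C)(C(=O)OCC[Si](C)(C)C)[C@H]1CCC(=O)C(=CC[C@@](C)(O[Si](CC)(CC)CC)[C@H]2COC(C)(C)O2)[C@]1(C)CC(=O)OCC[Si](C)(C)C | intermediate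
30 | 2-(trimethylsilyl)ethyl 2-[(1S,2R,3S)-3-{(3R)-3-[(4R)-2,2-dimethyl-1,3-dioxolan-4-yl]-3-[(triethylsilyl)oxy]butyl}-2-methyl-4-oxo-2-{2-oxo-2-[2-(trimethylsilyl)ethoxy]ethyl}cyclohexyl]-2-methylpropanoate | CC(C)(C(=O)OCC[Si](C)(C)C)[C@H]1CCC(=O)[C@@H](CC[C@@](C)(O[Si](CC)(CC)CC)[C@H]2COC(C)(C)O2)[C@]1(C)CC(=O)OCC[Si](C)(C)C | intermediate
31 | C8 tertiary alcohol from 30 (4-hydroxy-2,4-dimethyl, C8 epimers) | CC(C)(C(=O)OCC[Si](C)(C)C)[C@H]1CCC(C)(O)[C@@H](CC[C@@](C)(O[Si](CC)(CC)CC)[C@H]2COC(C)(C)O2)[C@]1(C)CC(=O)OCC[Si](C)(C)C | intermediate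
32 | C8/C13 diol (31 without the triethylsilyl group) | CC(C)(C(=O)OCC[Si](C)(C)C)[C@H]1CCC(C)(O)[C@@H](CC[C@@](C)(O)[C@H]2COC(C)(C)O2)[C@]1(C)CC(=O)OCC[Si](C)(C)C | intermediate (not isolated)
33 | pyran acetonide: (2R,4aS,5R,6S,8aS)-octahydrochromene diester with a (4R)-2,2-dimethyl-1,3-dioxolan-4-yl group at C2 | CC(C)(C(=O)OCC[Si](C)(C)C)[C@H]1CC[C@]2(C)O[C@@](C)([C@H]3COC(C)(C)O3)CC[C@H]2[C@]1(C)CC(=O)OCC[Si](C)(C)C | intermediate (not isolated)
34 | 2-(trimethylsilyl)ethyl 2-[(2R,4aS,5R,6S,8aS)-2-[(1R)-1,2-dihydroxyethyl]-2,5,8a-trimethyl-5-{2-oxo-2-[2-(trimethylsilyl)ethoxy]ethyl}octahydro-2H-chromen-6-yl]-2-methylpropanoate | CC(C)(C(=O)OCC[Si](C)(C)C)[C@H]1CC[C@]2(C)O[C@@](C)([C@H](O)CO)CC[C@H]2[C@]1(C)CC(=O)OCC[Si](C)(C)C | intermediate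
35 | primary p-toluenesulfonate of 34 | CC(C)(C(=O)OCC[Si](C)(C)C)[C@H]1CC[C@]2(C)O[C@@](C)([C@H](O)COS(=O)(=O)c3ccc(C)cc3)CC[C@H]2[C@]1(C)CC(=O)OCC[Si](C)(C)C | intermediate (not isolated)
36 | bis[2-(trimethylsilyl)ethyl] ester of 37 | CC(C)(C(=O)OCC[Si](C)(C)C)[C@H]1CC[C@]2(C)O[C@@](C)([C@H]3CO3)CC[C@H]2[C@]1(C)CC(=O)OCC[Si](C)(C)C | intermediate
37 | 2-[(2R,4aS,5R,6S,8aS)-5-(carboxymethyl)-2,5,8a-trimethyl-2-[(2R)-oxiran-2-yl]octahydro-2H-chromen-6-yl]-2-methylpropanoic acid | CC(C)(C(=O)O)[C@H]1CC[C@]2(C)O[C@@](C)([C@H]3CO3)CC[C@H]2[C@]1(C)CC(=O)O | target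

**Step count**

Total step count: 21.
Longest linear sequence: 13 steps (steps 1–6 then 15–21; the branch through steps 7–12 then 15–21 is equally long; the branch through steps 13–14 is shorter).

**Steps most likely to fail, with fallbacks**

Step 6. The aldol could close the other way (the acetyl methyl attacking the unhindered ketone, giving the 6-substituted 3-methylcyclohexenone, the known outcome under plain base), and C5 could partly epimerise. The fallback sets out from 7 and comes back at 14. Only the enol ether of 7 is ozonised (1.0 equiv O3, −78 °C, then Me2S), which gives (3S)-2,2-dimethyl-6-oxo-3-(prop-1-en-2-yl)heptanoic acid F1 with the isopropenyl group intact. Mitsunobu esterification with 10 gives its 2-(trimethylsilyl)ethyl ester F2. Kinetic deprotonation of the methyl ketone with LiN(iPr)2, trapping with ClP(O)(OEt)2 and a second portion of LiN(iPr)2 (enol phosphate to phosphonate rearrangement) give the beta-keto phosphonate F3. Ozonolysis of the isopropenyl group then gives the acetyl beta-keto phosphonate F4. An intramolecular Horner–Wadsworth–Emmons olefination (LiCl, DBU, MeCN) can only join C9 to C10 and delivers 14.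

Step 15. The Mukaiyama–Michael addition must form a quaternary centre next to the very bulky C5 substituent (1,2-addition or no reaction are possible), and the hindered enol ether must then undergo the aldol. The fallback sets out from 14 and comes back at 30. Hosomi–Sakurai allylation (CH2=CHCH2SiMe3, TiCl4, CH2Cl2, −78 °C, anti to the C5 substituent) with trapping of the titanium enolate by 22 gives the C10-allyl aldol F5. MsCl/Et3N then DBU gives the C10-allyl exocyclic enone F6. Conjugate reduction with [(Ph3P)CuH]6, which leaves the allyl group alone, gives the C10-allyl ketone F7 with the C9 hydrogen delivered last. OsO4 (cat.)/NaIO4 cleaves the allyl group to the C10 acetaldehyde F8, NaClO2/NaH2PO4/2-methyl-2-butene gives the C10 acetic acid F9, and Mitsunobu esterification with 10 gives 30.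

Step 19. The C8 cation may eliminate or rearrange instead of being trapped, or be trapped with the wrong ring fusion. The fallback sets out from 30 (replacing steps 18 and 19) and comes back at 34. Wittig methylenation (Ph3PCH3Br, KOtBu, toluene, 80 °C) gives the C8 exocyclic methylene compound F10. PPTS in MeOH removes the triethylsilyl group to give the C13 tertiary alcohol F11. Intramolecular alkoxymercuration with Hg(OAc)2 in THF (Markovnikov, oxygen entering C8 from the equatorial side) gives the acetoxymercuriomethyl pyran F12. NaBH4/NaOH demercuration gives 33, which is hydrolysed with AcOH/H2O to 34.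

**Further compounds**

F1 | step 6 | (3S)-2,2-dimethyl-6-oxo-3-(prop-1-en-2-yl)heptanoic acid | CC(C)(C(=O)O)[C@H](C(C)=C)CCC(C)=O
F2 | step 6 | 2-(trimethylsilyl)ethyl (3S)-2,2-dimethyl-6-oxo-3-(prop-1-en-2-yl)heptanoate | CC(C)(C(=O)OCC[Si](C)(C)C)[C@H](C(C)=C)CCC(C)=O
F3 | step 6 | 2-(trimethylsilyl)ethyl (3S)-7-(diethoxyphosphoryl)-2,2-dimethyl-6-oxo-3-(prop-1-en-2-yl)heptanoate | CC(C)(C(=O)OCC[Si](C)(C)C)[C@H](C(C)=C)CCC(=O)CP(=O)(OCC)OCC
F4 | step 6 | 2-(trimethylsilyl)ethyl (3R)-3-acetyl-7-(diethoxyphosphoryl)-2,2-dimethyl-6-oxoheptanoate | CC(C)(C(=O)OCC[Si](C)(C)C)[C@H](C(C)=O)CCC(=O)CP(=O)(OCC)OCC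
F5 | step 15 | C10-allyl aldol: 2-(trimethylsilyl)ethyl 2-[(1S,2R)-3-{(3R)-3-[(4R)-2,2-dimethyl-1,3-dioxolan-4-yl]-1-hydroxy-3-[(triethylsilyl)oxy]butyl}-2-methyl-4-oxo-2-(prop-2-en-1-yl)cyclohexyl]-2-methylpropanoate | CC(C)(C(=O)OCC[Si](C)(C)C)[C@H]1CCC(=O)C(C(O)C[C@@](C)(O[Si](CC)(CC)CC)[C@H]2COC(C)(C)O2)[C@]1(C)CC=C
F6 | step 15 | C10-allyl exocyclic enone (butylidene analogue of F5) | CC(C)(C(=O)OCC[Si](C)(C)C)[C@H]1CCC(=O)C(=CC[C@@](C)(O[Si](CC)(CC)CC)[C@H]2COC(C)(C)O2)[C@]1(C)CC=C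
F7 | step 15 | C10-allyl ketone: (1S,2R,3S)-2-(prop-2-en-1-yl) analogue of 30 | CC(C)(C(=O)OCC[Si](C)(C)C)[C@H]1CCC(=O)[C@@H](CC[C@@](C)(O[Si](CC)(CC)CC)[C@H]2COC(C)(C)O2)[C@]1(C)CC=C
F8 | step 15 | C10 acetaldehyde: (1S,2R,3S)-2-(2-oxoethyl) analogue of 30 | CC(C)(C(=O)OCC[Si](C)(C)C)[C@H]1CCC(=O)[C@@H](CC[C@@](C)(O[Si](CC)(CC)CC)[C@H]2COC(C)(C)O2)[C@]1(C)CC=O
F9 | step 15 | C10 acetic acid: (1S,2R,3S)-2-(carboxymethyl) analogue of 30 | CC(C)(C(=O)OCC[Si](C)(C)C)[C@H]1CCC(=O)[C@@H](CC[C@@](C)(O[Si](CC)(CC)CC)[C@H]2COC(C)(C)O2)[C@]1(C)CC(=O)O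
F10 | step 19 | C8 exocyclic methylene compound (4-methylidene analogue of 30) | CC(C)(C(=O)OCC[Si](C)(C)C)[C@H]1CCC(=C)[C@@H](CC[C@@](C)(O[Si](CC)(CC)CC)[C@H]2COC(C)(C)O2)[C@]1(C)CC(=O)OCC[Si](C)(C)C
F11 | step 19 | C13 tertiary alcohol (F10 without the triethylsilyl group) | CC(C)(C(=O)OCC[Si](C)(C)C)[C@H]1CCC(=C)[C@@H](CC[C@@](C)(O)[C@H]2COC(C)(C)O2)[C@]1(C)CC(=O)OCC[Si](C)(C)C
F12 | step 19 | acetoxymercuriomethyl pyran (33 with CH2HgOAc in place of the C8 methyl) | CC(C)(C(=O)OCC[Si](C)(C)C)[C@H]1CC[C@]2(C[Hg]OC(C)=O)O[C@@](C)([C@H]3COC(C)(C)O3)CC[C@H]2[C@]1(C)CC(=O)OCC[Si](C)(C)C
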